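Ring B of the target has oxygen at C6 and C9 (para) and methyl groups at C8 and C10: the pattern of 2,6-dimethyl-1,4-benzoquinone, whose C5=C10 bond can act as dienophile. A Diels–Alder reaction with 3-silyloxy-4-methylpenta-1,3-diene forms C1–C10 and C4–C5 at once, closing ring A with the C10 quaternary centre and the C4 gem-dimethyl group and leaving C3 as a silyl enol ether. The racemic cis adduct is resolved; the three carbonyls are then handled one by one (C6 reduced, C9 methylenated and epoxidised, C3 unmasked last). A C16-silylated 3-furylmethyl Grignard reagent opens the 9α,11-epoxide, and silyl-directed photooxygenation gives the C16 lactone carbonyl.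

Key step: step 2

Remarks:
- Numbering is that of labdanes: ring A = C1–C5, C10; ring B = C5–C10; C11–C12 link C9 to C13 of the five-membered ring C13–C16 (ring O between C15 and C16); β is the face of the C10 methyl, α the opposite face.
- Assumption: 4-methylpent-1-en-3-one is bought as the stabilised liquid and distilled before use.
- A plain 3-alkylfuran would be oxidised to the lactone regioisomer with the carbonyl at C15, so the furan carries a silyl group on C16.

Step 1
Reactants: 1 4-methylpent-1-en-3-one
Product: 2 3-(tert-butyldimethylsilyloxy)-4-methylpenta-1,3-diene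
Conditions: TBSOTf, Et3N, CH2Cl2, 0 °C → rt
Reagents that add atoms: tert-butyldimethylsilyl triflate, CC(C)(C)[Si](C)(C)OS(=O)(=O)C(F)(F)F
Why: Silyl enol ether formation by soft enolisation (silyl triflate/amine); the isopropyl methine is the only enolisable position, so the cross-conjugated dienol ether should form as one regioisomer with no stereo-element.

Step 2
Reactants: 2 3-(tert-butyldimethylsilyloxy)-4-methylpenta-1,3-diene; 3 2,6-dimethyl-1,4-benzoquinone
Product: 4 racemic cis adduct, rac-(4aR,8aS)-6-(tert-butyldimethylsilyloxy)-2,5,5,8a-tetramethyl-4a,5,8,8a-tetrahydronaphthalene-1,4-dione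
Conditions: 2 (2 equiv), CH2Cl2, 13 kbar, 25 °C, 72 h
Reagents that add atoms: none
Why: A concerted, asynchronous normal-demand [4+2] cycloaddition joins the electron-rich 2-silyloxydiene to the C5=C10 double bond of the quinone; the closest known reaction type is the Diels–Alder addition of 2-silyloxy-1,3-dienes to alkyl-1,4-benzoquinones, run here under pressure as is done for dienes with a disubstituted terminus. Ring A is closed as a six-membered carbocycle by the cycloaddition itself, both σ-bonds (C1–C10 and C4–C5) forming suprafacially on one face of the quinone. C5 and C10 are therefore cis by the suprafacial nature of the addition, whereas nothing controls the quinone face, so 4 is racemic and the antipodes are separated in step 3. The selectivity needed is regiochemical: the silyloxy group makes the CMe2 terminus (C4) the nucleophilic end, C5 is the unsubstituted carbon β to the C9 carbonyl, and the other orientation would join two fully substituted carbons, so polarisation and sterics both place C4 on C5 and C1 on C10. The two methyl-bearing C=C bonds of the quinone are equivalent by symmetry and the diene termini carry no stereo-label, so neither site nor endo/exo selectivity matters. Pressure offsets the s-cis penalty imposed by the Z-methyl group of the diene without acid that could divert the silyl enol ether into conjugate addition.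

Step 3
Reactants: 4 racemic cis adduct
Product: 5 (4aR,8aS)-adduct (5β-H; 10β-CH3)
Conditions: preparative HPLC, amylose tris(3,5-dimethylphenylcarbamate) phase, hexane/i-PrOH
Reagents that add atoms: none
Why: Resolution of a racemate by chromatography on a chiral stationary phase; C10 is quaternary and C5 can only epimerise to a diastereomer, so the antipodes cannot racemise, and the wanted one is to be identified by anomalous-dispersion X-ray analysis (Si) before it is carried on.

Step 4
Reactants: 5 (4aR,8aS)-adduct
Product: 7 trans-fused 3-(tert-butyldimethylsilyloxy)-2-ene-6,9-dione (5α-H; 8α-CH3; 10β-CH3), via cis-fused saturated dione 6 (not isolated)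
Conditions: H2 (1 atm), Pd/C, EtOAc, rt; filter; DBU, PhMe, 80 °C
Reagents that add atoms: none
Why: Catalytic hydrogenation should saturate the electron-poor ene-dione C7=C8 bond well before the hindered silyl enol ether, and base-mediated epimerisation through the C6 and C9 enolates (non-nucleophilic DBU leaves Si–O alone) should then give the trans-decalin (5α-H, also the kinetically open α-face protonation because the 4β- and 10β-methyls cover the β face) and the equatorial 8α-methyl.

Step 5
Reactants: 7 trans-fused 3-(tert-butyldimethylsilyloxy)-2-ene-6,9-dione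
Product: 8 6β-hydroxy-3-(tert-butyldimethylsilyloxy)-2-en-9-one (5α-H; 8α-CH3; 10β-CH3)
Conditions: L-Selectride, THF, −78 → −40 °C; aq. NH4Cl
Reagents that add atoms: none
Why: Chemoselective ketone reduction with a bulky trialkylborohydride: C6 is reached along the open α trajectory whereas C9 is flanked by quaternary C10 and the C8 methine, and since the β face of C6 is blocked by the syn-axial 4β- and 10β-methyls the hydride arrives from the α face and should give the axial 6β-alcohol.

Step 6
Reactants: 8 6β-hydroxy-3-(tert-butyldimethylsilyloxy)-2-en-9-one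
Product: 9 6β-hydroxy-3-(tert-butyldimethylsilyloxy)-2,9(11)-diene (exocyclic C9=C11H2)
Conditions: Ph3PCH3Br, KHMDS, PhMe, 0 → 90 °C (excess ylide)
Reagents that add atoms: methyltriphenylphosphonium bromide, C[P+](c1ccccc1)(c1ccccc1)c1ccccc1.[Br-]
Why: Wittig methylenation with the small unstabilised ylide at elevated temperature, as used for 2,2,6-trisubstituted cyclohexanones; the 6β-OH is merely deprotonated, the silyl enol ether is inert, and C8 keeps the equatorial methyl (the only epimer not syn-diaxial to the C10 methyl).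

Step 7
Reactants: 9 6β-hydroxy-3-(tert-butyldimethylsilyloxy)-2,9(11)-diene
Product: 11 9(11)-ene-3β,6β-diol, via 3-ketone 10 (not isolated)
Conditions: TBAF, AcOH, THF, 0 °C; then MeOH, NaBH4, 0 °C
Reagents that add atoms: none
Why: Fluoride desilylation of the silyl enol ether releases the C3 ketone, now the only carbonyl group, and borohydride reduction delivers hydride from the α face (the β face is shielded by the 4β- and 10β-methyls) to give the equatorial 3β-alcohol, as is usual for 4,4-dimethyl-3-ketones of this ring system.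

Step 8
Reactants: 11 9(11)-ene-3β,6β-diol
Product: 12 3β-(triethylsilyloxy)-9(11)-en-6β-ol
Conditions: TESCl, imidazole, DMF, 0 °C
Reagents that add atoms: chlorotriethylsilane, CC[Si](CC)(CC)Cl
Why: Silyl ether protection; only the equatorial 3β-OH should react, since the axial 6β-OH is 1,3-diaxial to the 4β- and 10β-methyls and inert to silyl chlorides.

Step 9
Reactants: 12 3β-(triethylsilyloxy)-9(11)-en-6β-ol
Product: 13 9α,11-epoxy-3β-(triethylsilyloxy)-6β-ol
Conditions: mCPBA, NaHCO3, CH2Cl2, 0 °C
Reagents that add atoms: 3-chloroperoxybenzoic acid, OOC(=O)c1cccc(Cl)c1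
Why: Prilezhaev epoxidation of the exocyclic 1,1-disubstituted alkene; the peracid should approach C9=C11 from the α face, anti to the axial 10β-methyl on the neighbouring carbon, so that oxygen ends up 9α (axial) and C11 β (equatorial).

Step 10
Reactants: 14 3-furanmethanol
Product: 16 [2-(trimethylsilyl)furan-3-yl]methanol, via bis-silylated furan 15 (not isolated)
Conditions: n-BuLi (2.2 equiv), THF, −78 → 0 °C; TMSCl (2.3 equiv); then K2CO3, MeOH
Reagents that add atoms: chlorotrimethylsilane, C[Si](C)(C)Cl
Why: Alkoxide-directed ortho-lithiation of the furanmethanol dianion at C2, C- and O-silylation, then selective methanolysis of the O–Si bond; the C2 silyl group later fixes the lactone carbonyl at this carbon (C16) and blocks attack through the ring of the furylmethyl organometallic.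

Step 11
Reactants: 16 [2-(trimethylsilyl)furan-3-yl]methanol
Product: 18 3-(chloromethyl)-2-(trimethylsilyl)furan, via mesylate 17 (not isolated)
Conditions: MsCl, 2,4,6-collidine, LiCl, DMF, 0 °C
Reagents that add atoms: lithium chloride, [Li+].[Cl-]
Why: One-pot sulfonylation and SN2 chloride exchange under non-acidic conditions, which suits the acid-labile furylmethyl and C–Si functions; no stereocentre is involved.

Step 12
Reactants: 13 9α,11-epoxy-3β-(triethylsilyloxy)-6β-ol; 18 3-(chloromethyl)-2-(trimethylsilyl)furan
Product: 20 3β-(triethylsilyloxy)-6β,9α-diol with the β-CH2CH2-[2-(trimethylsilyl)furan-3-yl] chain on C9, via Grignard reagent 19 (not isolated)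
Conditions: 18, Mg, THF, 0 °C; then 13, CuI (10 mol %), THF, −30 → 0 °C (3 equiv of 19); aq. NH4Cl
Reagents that add atoms: none
Why: Copper-catalysed Grignard opening of a 2,2-disubstituted epoxide by SN2 attack at the CH2 carbon C11 forms C11–C12 without touching C9, so the 9α-oxygen set in step 9 becomes the tertiary 9α-alcohol; one equivalent of 19 is spent on the 6β-OH.

Step 13
Reactants: 20 3β-(triethylsilyloxy)-6β,9α-diol with silylfuran side chain
Product: 21 6β-acetate of 20
Conditions: Ac2O, DMAP, pyridine, 50 °C
Reagents that add atoms: acetic anhydride, CC(=O)OC(C)=O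
Why: DMAP-catalysed acylation; the hindered secondary 6β-OH is the only hydroxyl that can be acetylated, the tertiary 9α-OH (next to quaternary C10) being inert and O3 silylated.

Step 14
Reactants: 21 6β-acetate with silylfuran side chain
Product: 24 6β-acetoxy-9α-hydroxy-3β-(triethylsilyloxy)labd-13-en-16,15-olide, via γ-hydroxybutenolide 22 (not isolated), via (Z)-hydroxy acid 23 (not isolated)
Conditions: O2, hν, TPP, CH2Cl2, −78 °C; then MeOH, NaBH4, 0 °C; then 1 M HCl to pH 3
Reagents that add atoms: oxygen, O=O
Why: Singlet-oxygen [4+2] photooxygenation of the 2-silylfuran, in which silyl migration within the endoperoxide turns the silylated carbon C16 into the carboxyl carbon and C15 into the hemiacetal carbon, followed by borohydride reduction of the masked C15 aldehyde and acid-induced lactonisation of the (Z)-hydroxy acid, should give the α-substituted butenolide (C16=O, C15H2–O) and not its regioisomer; the hindered acetate and the carboxylate stage are not reduced.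

Step 15
Reactants: 24 6β-acetoxy-9α-hydroxy-3β-(triethylsilyloxy)labd-13-en-16,15-olide
Product: 25 6β-acetoxy-3β,9α-dihydroxylabd-13-en-16,15-olide (CNP0513254.1)
Conditions: HF·pyridine, pyridine, THF, 0 °C → rt
Reagents that add atoms: none
Why: Fluoride-mediated cleavage of the triethylsilyl ether under mildly acidic conditions that leave the acetate, the butenolide and the tertiary alcohol untouched; all stereocentres are already in place.

Compound list
1 | 4-methylpent-1-en-3-one | CC(C)C(=O)C=C | starting material
2 | 3-(tert-butyldimethylsilyloxy)-4-methylpenta-1,3-diene | C=CC(O[Si](C)(C)C(C)(C)C)=C(C)C | intermediate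
3 | 2,6-dimethyl-1,4-benzoquinone | CC1=CC(=O)C=C(C)C1=O | starting material
4 | rac-(4aR,8aS)-6-(tert-butyldimethylsilyloxy)-2,5,5,8a-tetramethyl-4a,5,8,8a-tetrahydronaphthalene-1,4-dione (racemic cis adduct; the antipode carried on is drawn) | O=C1C=C(C)C(=O)[C@@]2(C)CC=C(O[Si](C)(C)C(C)(C)C)C(C)(C)[C@@H]12 | intermediate
5 | (4aR,8aS)-enantiomer of 4 (5β-H, 10β-CH3; C3 silyl enol ether; 7-ene-6,9-dione) | O=C1C=C(C)C(=O)[C@@]2(C)CC=C(O[Si](C)(C)C(C)(C)C)C(C)(C)[C@@H]12 | intermediate
6 | cis-fused 3-(tert-butyldimethylsilyloxy)-2-ene-6,9-dione (5β-H, 10β-CH3, C8 epimers) | O=C1CC(C)C(=O)[C@@]2(C)CC=C(O[Si](C)(C)C(C)(C)C)C(C)(C)[C@@H]12 | intermediate (not isolated)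
7 | trans-fused 3-(tert-butyldimethylsilyloxy)-2-ene-6,9-dione (5α-H, 8α-CH3, 10β-CH3) | O=C1C[C@@H](C)C(=O)[C@@]2(C)CC=C(O[Si](C)(C)C(C)(C)C)C(C)(C)[C@H]12 | intermediate
8 | 6β-hydroxy-3-(tert-butyldimethylsilyloxy)-2-en-9-one (5α-H, 8α-CH3, 10β-CH3) | O[C@@H]1C[C@@H](C)C(=O)[C@@]2(C)CC=C(O[Si](C)(C)C(C)(C)C)C(C)(C)[C@H]12 | intermediate
9 | 6β-hydroxy-3-(tert-butyldimethylsilyloxy)-2,9(11)-diene | O[C@@H]1C[C@@H](C)C(=C)[C@@]2(C)CC=C(O[Si](C)(C)C(C)(C)C)C(C)(C)[C@H]12 | intermediate
10 | 6β-hydroxy-9(11)-en-3-one | O[C@@H]1C[C@@H](C)C(=C)[C@@]2(C)CCC(=O)C(C)(C)[C@H]12 | intermediate (not isolated)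
11 | 9(11)-ene-3β,6β-diol | O[C@@H]1C[C@@H](C)C(=C)[C@@]2(C)CC[C@H](O)C(C)(C)[C@H]12 | intermediate
12 | 3β-(triethylsilyloxy)-9(11)-en-6β-ol | O[C@@H]1C[C@@H](C)C(=C)[C@@]2(C)CC[C@H](O[Si](CC)(CC)CC)C(C)(C)[C@H]12 | intermediate
13 | 9α,11-epoxy-3β-(triethylsilyloxy)-6β-ol (epoxide O α, C11 β) | O[C@@H]1C[C@@H](C)[C@]3(CO3)[C@@]2(C)CC[C@H](O[Si](CC)(CC)CC)C(C)(C)[C@H]12 | intermediate
14 | 3-furanmethanol | OCc1ccoc1 | starting material
15 | 2-(trimethylsilyl)-3-[(trimethylsilyloxy)methyl]furan | C[Si](C)(C)OCc1ccoc1[Si](C)(C)C | intermediate (not isolated)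
16 | [2-(trimethylsilyl)furan-3-yl]methanol | OCc1ccoc1[Si](C)(C)C | intermediate
17 | [2-(trimethylsilyl)furan-3-yl]methyl methanesulfonate | CS(=O)(=O)OCc1ccoc1[Si](C)(C)C | intermediate (not isolated)
18 | 3-(chloromethyl)-2-(trimethylsilyl)furan | ClCc1ccoc1[Si](C)(C)C | intermediate
19 | {[2-(trimethylsilyl)furan-3-yl]methyl}magnesium chloride | Cl[Mg]Cc1ccoc1[Si](C)(C)C | intermediate (not isolated)
20 | 3β-(triethylsilyloxy)-6β,9α-diol with β-CH2CH2-[2-(trimethylsilyl)furan-3-yl] on C9 (16-silyl furanolabdane) | O[C@@H]1C[C@@H](C)[C@](O)(CCc3ccoc3[Si](C)(C)C)[C@@]2(C)CC[C@H](O[Si](CC)(CC)CC)C(C)(C)[C@H]12 | intermediate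
21 | 6β-acetate of 20 | CC(=O)O[C@@H]1C[C@@H](C)[C@](O)(CCc3ccoc3[Si](C)(C)C)[C@@]2(C)CC[C@H](O[Si](CC)(CC)CC)C(C)(C)[C@H]12 | intermediate
22 | 6β-acetoxy-9α,15-dihydroxy-3β-(triethylsilyloxy)labd-13-en-16,15-olide (C15 epimers) | CC(=O)O[C@@H]1C[C@@H](C)[C@](O)(CCC3=CC(O)OC3=O)[C@@]2(C)CC[C@H](O[Si](CC)(CC)CC)C(C)(C)[C@H]12 | intermediate (not isolated)
23 | (13Z)-6β-acetoxy-9α,15-dihydroxy-3β-(triethylsilyloxy)labd-13-en-16-oic acid | CC(=O)O[C@@H]1C[C@@H](C)[C@](O)(CC/C(C(=O)O)=C/CO)[C@@]2(C)CC[C@H](O[Si](CC)(CC)CC)C(C)(C)[C@H]12 | intermediate (not isolated)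
24 | 6β-acetoxy-9α-hydroxy-3β-(triethylsilyloxy)labd-13-en-16,15-olide | CC(=O)O[C@@H]1C[C@@H](C)[C@](O)(CCC3=CCOC3=O)[C@@]2(C)CC[C@H](O[Si](CC)(CC)CC)C(C)(C)[C@H]12 | intermediate
25 | 6β-acetoxy-3β,9α-dihydroxylabd-13-en-16,15-olide (CNP0513254.1) | CC(=O)O[C@@H]1C[C@@H](C)[C@](O)(CCC2=CCOC2=O)[C@@]2(C)CC[C@H](O)C(C)(C)[C@H]12 | target

Total step count: 15.
Longest linear sequence: 13 steps (steps 1–9 and 12–15, from 4-methylpent-1-en-3-one); steps 10–11 are the furan branch.

Steps most likely to fail

1. Step 2. The cycloaddition may be too slow: the Z-methyl of the CMe2 terminus disfavours the s-cis diene and both new bonds form at crowded carbons. Hydrolysis or oligomerisation of 2, or conjugate addition followed by aromatisation to a hydroquinone, may then win. The fallback uses a more electron-poor dienophile with a removable activating group and sets out from 3. Addition of Br2 (CHCl3, 0 °C) should give 5,6-dibromo-2,6-dimethylcyclohex-2-ene-1,4-dione F1, and Et3N should eliminate HBr to 2-bromo-3,5-dimethyl-1,4-benzoquinone F2, whose bromine sits on the future C7. Cycloaddition of 2 to the unbrominated C=C bond under the conditions of step 2 should give, with the same regiochemistry, the racemic 7-bromo adduct F3. Chiral-phase HPLC should give its (4aR,8aS)-enantiomer F4. H2, Pd/C, Et3N (hydrogenolysis of C7–Br together with saturation of C7=C8) followed by DBU should lead back to the route at 7.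

2. Step 12. SN2 attack at the neopentyl-type C11 may be slower than Lewis-acid-induced rearrangement of the epoxide to a C9 aldehyde, halohydrin formation or Wurtz coupling of the Grignard reagent. The fallback replaces substitution by C11=C12 olefination and sets out from 12. OsO4/NMO (same α-face preference as the peracid) should give the 3β-(triethylsilyloxy)-6β,9α,11-triol F5. TEMPO/NaOCl should oxidise only the primary alcohol to the 9α-hydroxy-11-aldehyde F6. The ylide from {[2-(trimethylsilyl)furan-3-yl]methyl}triphenylphosphonium chloride F7 (18 + PPh3, then NaHMDS) should convert F6 into the C11=C12 alkene F8 (either geometry). Diimide (o-nitrobenzenesulfonylhydrazide, Et3N) should saturate this bond without touching the furan, which returns to the route at 20.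

3. Step 6. The basic ylide may enolise the hindered C9 ketone instead of adding to it, so that the ketone is recovered. The fallback is a Peterson olefination through a non-basic organocerium reagent and sets out from 8. Me3SiCH2Li/CeCl3 (THF, −78 °C) should add to C9 to give the 9-hydroxy-9-(trimethylsilylmethyl) compound F9, and KH (THF) should induce syn-elimination of silanolate to the exocyclic alkene, returning to the route at 9.

Further compounds
F1 | step 2 | 5,6-dibromo-2,6-dimethylcyclohex-2-ene-1,4-dione | CC1=CC(=O)C(Br)C(C)(Br)C1=O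
F2 | step 2 | 2-bromo-3,5-dimethyl-1,4-benzoquinone | CC1=CC(=O)C(Br)=C(C)C1=O
F3 | step 2 | rac-(4aR,8aS)-3-bromo-6-(tert-butyldimethylsilyloxy)-2,5,5,8a-tetramethyl-4a,5,8,8a-tetrahydronaphthalene-1,4-dione | O=C1C(Br)=C(C)C(=O)[C@@]2(C)CC=C(O[Si](C)(C)C(C)(C)C)C(C)(C)[C@@H]12
F4 | step 2 | (4aR,8aS)-enantiomer of F3 | O=C1C(Br)=C(C)C(=O)[C@@]2(C)CC=C(O[Si](C)(C)C(C)(C)C)C(C)(C)[C@@H]12
F5 | step 12 | 3β-(triethylsilyloxy)-6β,9α,11-triol | O[C@@H]1C[C@@H](C)[C@](O)(CO)[C@@]2(C)CC[C@H](O[Si](CC)(CC)CC)C(C)(C)[C@H]12
F6 | step 12 | 6β,9α-dihydroxy-3β-(triethylsilyloxy)-11-al | O[C@@H]1C[C@@H](C)[C@](O)(C=O)[C@@]2(C)CC[C@H](O[Si](CC)(CC)CC)C(C)(C)[C@H]12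
F7 | step 12 | {[2-(trimethylsilyl)furan-3-yl]methyl}triphenylphosphonium chloride | C[Si](C)(C)c1occc1C[P+](c1ccccc1)(c1ccccc1)c1ccccc1.[Cl-]
F8 | step 12 | 11-ene analogue of 20 (C11=C12, E/Z) | O[C@@H]1C[C@@H](C)[C@](O)(C=Cc3ccoc3[Si](C)(C)C)[C@@]2(C)CC[C@H](O[Si](CC)(CC)CC)C(C)(C)[C@H]12
F9 | step 6 | 6β,9-dihydroxy-9-(trimethylsilylmethyl)-3-(tert-butyldimethylsilyloxy)-2-ene (C9 epimer not assigned) | O[C@@H]1C[C@@H](C)C(O)(C[Si](C)(C)C)[C@@]2(C)CC=C(O[Si](C)(C)C(C)(C)C)C(C)(C)[C@H]12
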